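The oxolane ring is disconnected at O1: its four carbons C2–C5 are carried as a prochiral 3-(arylmethyl)cyclobutanone, and O1 is inserted between C2 and C5 by a catalytic enantioselective Baeyer–Villiger oxidation. This step exploits the unsubstituted C2H2–O1–C5H2 unit: the two α-methylenes of the cyclobutanone are enantiotopic, so one operation expands the four-membered ring to the five-membered ring and fixes C4 (R). The lactone carbonyl (future C2) then carries an aldol condensation; copper-catalysed conjugate borylation and protonation anti to the C4 benzyl group set C3 and the carbinol carbon, and C2 is reduced to CH2 without opening the ring. The boronate masks the benzylic alcohol to the end.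

Key step: step 2

Remark on numbering: the oxolane is numbered O1, C2, C3 (carries the carbinol side chain), C4 (carries the benzyl group), C5; the lactones use the same numbers, with C2 as the carbonyl carbon. The target is the 3,4-cis isomer (3S,4R) with an (S)-carbinol.

Assumption: compounds 1, 2 and 6 are taken as commercial. The sense of induction of the chiral acid in step 2 and of the chiral diphosphine in step 4 is assumed as written; the antipode of each is available if the opposite sense is found. The chiral diol in the fallback to step 2 is available as either enantiomer.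

Step 1
Reactants: 1 2-(benzyloxy)-4-bromo-1-methoxybenzene; 2 3-(bromomethyl)cyclobutan-1-one
Product: 3 3-[3-(benzyloxy)-4-methoxybenzyl]cyclobutan-1-one
Conditions: NiI2 (10 mol%), 4,4'-di-tert-butyl-2,2'-bipyridine (10 mol%), NaI (25 mol%), pyridine (10 mol%), Zn dust (2 equiv), DMPU, 60 °C
Reagents that add atoms: none
Why: Nickel-catalysed cross-electrophile (reductive) coupling of an aryl bromide with a primary alkyl bromide, with Zn as terminal reductant; the ketone is tolerated, the cyclobutylmethyl radical should be captured by nickel faster than it ring-opens, and no stereocentre is formed.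

Step 2
Reactants: 3 3-[3-(benzyloxy)-4-methoxybenzyl]cyclobutan-1-one
Product: 5 (R)-4-[3-(benzyloxy)-4-methoxybenzyl]dihydrofuran-2(3H)-one, via Criegee perhydrate 4 (not isolated)
Conditions: (S)-3,3'-di(pyren-1-yl)-H8-BINOL hydrogen phosphate (10 mol%), 30% aq H2O2 (1.5 equiv), CHCl3, −40 °C
Reagents that add atoms: hydrogen peroxide, OO
Why: Organocatalytic enantioselective Baeyer–Villiger oxidation: the chiral phosphoric acid activates the strained ketone and H2O2 by hydrogen bonding, the perhydrate 4 forms, and one α-methylene migrates from carbon to oxygen with loss of water. The closest known reaction type is the chiral-Brønsted-acid-catalysed Baeyer–Villiger desymmetrisation of 3-substituted cyclobutanones with aqueous H2O2. No ring is closed by cyclisation: the five-membered lactone arises from the four-membered ketone by a 1,2-shift that inserts O1 between the carbonyl carbon and one α-carbon (4 → 5 ring expansion, driven by release of ring strain). The new stereocentre C4 (former C3 of the cyclobutanone) is set because the catalyst alone decides which of the two enantiotopic CH2 groups migrates within its hydrogen-bonded chiral pocket. The step needs enantiotopic-group selectivity (catalyst) and chemoselectivity for the ketone over the electron-rich arene and the benzyl ether (secured by the electrophilicity of the strained carbonyl and the mildness of H2O2 at low temperature); regiochemistry is no issue, since both α-carbons are CH2 and either migration gives the same constitution.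

Step 3
Reactants: 5 (R)-4-[3-(benzyloxy)-4-methoxybenzyl]dihydrofuran-2(3H)-one; 6 3-(benzyloxy)-4-methoxybenzaldehyde
Product: 10 (R,E)-4-[3-(benzyloxy)-4-methoxybenzyl]-3-[3-(benzyloxy)-4-methoxybenzylidene]dihydrofuran-2(3H)-one, via lithium enolate 7 (not isolated), via lithium aldolate 8 (not isolated), via aldol mesylate 9 (not isolated)
Conditions: LiN(i-Pr)2 (LDA, 1.1 equiv), THF, −78 °C; 6; MsCl (1.5 equiv), −78 to 0 °C; DBU (3 equiv), 0 °C to rt
Reagents that add atoms: none
Why: Aldol condensation in one flask (aldol addition of the lactone lithium enolate, O-mesylation, E1cB elimination with DBU), which should give the thermodynamically preferred E-arylidene; C4 is not acidic in 5 and DBU exposure is kept short and cold so that it is not touched in 10.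

Step 4
Reactants: 10 (R,E)-4-[3-(benzyloxy)-4-methoxybenzyl]-3-[3-(benzyloxy)-4-methoxybenzylidene]dihydrofuran-2(3H)-one
Product: 11 (3S,4R)-4-[3-(benzyloxy)-4-methoxybenzyl]-3-{(S)-[3-(benzyloxy)-4-methoxyphenyl](4,4,5,5-tetramethyl-1,3,2-dioxaborolan-2-yl)methyl}dihydrofuran-2(3H)-one (3,4-cis)
Conditions: CuCl (5 mol%), NaOt-Bu (10 mol%), (R)-1-[(S)-2-(diphenylphosphino)ferrocenyl]ethyldicyclohexylphosphine (5.5 mol%), bis(pinacolato)diboron (B2pin2, 1.2 equiv), MeOH (2 equiv), THF, 0 °C to rt
Reagents that add atoms: bis(pinacolato)diboron, CC1(C)OB(OC1(C)C)B1OC(C)(C)C(C)(C)O1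
Why: Copper-catalysed enantioselective conjugate (β-) borylation of an α,β-unsaturated lactone with protonation by MeOH: the ligated Cu–Bpin species should add to the s-cis-locked E-enoate from the face anti to the C4 arylmethyl group (Re face of the benzylidene carbon; substrate bias reinforced by the matched diphosphine) to set the benzylic C–B centre (S), and the copper enolate should be protonated on the same less hindered face to set C3 (S), giving the 3,4-cis lactone.

Step 5
Reactants: 11 (3S,4R)-4-[3-(benzyloxy)-4-methoxybenzyl]-3-{(S)-[3-(benzyloxy)-4-methoxyphenyl](4,4,5,5-tetramethyl-1,3,2-dioxaborolan-2-yl)methyl}dihydrofuran-2(3H)-one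
Product: 12 (3S,4R)-4-[3-(benzyloxy)-4-methoxybenzyl]-3-{(S)-[3-(benzyloxy)-4-methoxyphenyl](4,4,5,5-tetramethyl-1,3,2-dioxaborolan-2-yl)methyl}tetrahydrofuran-2-ol (mixture of C2 epimers)
Conditions: i-Bu2AlH (DIBAL-H, 1.2 equiv), CH2Cl2, −78 °C; aq KNaC4H4O6 (potassium sodium tartrate) work-up
Reagents that add atoms: none
Why: Partial reduction of a lactone to the lactol with DIBAL-H through a tetrahedral aluminium hemiacetal that is stable at −78 °C; the pinacol boronate and benzyl ethers should be inert at this temperature, and the new C2 centre is an inconsequential anomeric mixture.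

Step 6
Reactants: 12 (3S,4R)-4-[3-(benzyloxy)-4-methoxybenzyl]-3-{(S)-[3-(benzyloxy)-4-methoxyphenyl](4,4,5,5-tetramethyl-1,3,2-dioxaborolan-2-yl)methyl}tetrahydrofuran-2-ol
Product: 13 2-{(S)-[3-(benzyloxy)-4-methoxyphenyl][(3S,4R)-4-[3-(benzyloxy)-4-methoxybenzyl]tetrahydrofuran-3-yl]methyl}-4,4,5,5-tetramethyl-1,3,2-dioxaborolane
Conditions: Et3SiH (3 equiv), BF3·OEt2 (1.5 equiv), CH2Cl2, −78 to −40 °C
Reagents that add atoms: none
Why: Lewis-acid-mediated ionic hydrogenation of a lactol (reductive deoxygenation through the cyclic oxocarbenium ion, which Et3SiH should reduce at low temperature faster than C3 can enolise), so C2 becomes CH2 with the ring intact and the cis C3/C4 relationship preserved; the benzylic C–B bond, unlike a benzylic C–O bond, cannot ionise here.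

Step 7
Reactants: 13 2-{(S)-[3-(benzyloxy)-4-methoxyphenyl][(3S,4R)-4-[3-(benzyloxy)-4-methoxybenzyl]tetrahydrofuran-3-yl]methyl}-4,4,5,5-tetramethyl-1,3,2-dioxaborolane
Product: 14 2-methoxy-5-{[(3R,4S)-4-[(S)-(3-hydroxy-4-methoxyphenyl)(4,4,5,5-tetramethyl-1,3,2-dioxaborolan-2-yl)methyl]tetrahydrofuran-3-yl]methyl}phenol
Conditions: H2 (1 atm), Pd/C (10 wt%), EtOAc–MeOH, rt
Reagents that add atoms: none
Why: Catalytic hydrogenolysis of the two aryl benzyl ethers; the C–B bond, the oxolane and the stereocentres are inert, and because the benzylic oxygen is not yet present it cannot be hydrogenolysed.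

Step 8
Reactants: 14 2-methoxy-5-{[(3R,4S)-4-[(S)-(3-hydroxy-4-methoxyphenyl)(4,4,5,5-tetramethyl-1,3,2-dioxaborolan-2-yl)methyl]tetrahydrofuran-3-yl]methyl}phenol
Product: 16 (S)-[(3S,4R)-4-(3-hydroxy-4-methoxybenzyl)tetrahydrofuran-3-yl](3-hydroxy-4-methoxyphenyl)methanol, via borate ester 15 (not isolated)
Conditions: NaBO3·4H2O (4 equiv), THF–H2O (1:1), rt; then aq NH4Cl
Reagents that add atoms: sodium perborate (dimeric peroxoborate, used as the tetrahydrate), [Na+].[Na+].O[B-]1(O)OO[B-](O)(O)OO1
Why: Oxidation of a secondary alkyl pinacol boronate with perborate: the peroxide adds to boron and carbon migrates from boron to oxygen with retention of configuration, so hydrolysis of borate 15 should give the (S)-carbinol; perborate is mild enough for the free guaiacol-type phenols.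

Compound list
1 | 2-(benzyloxy)-4-bromo-1-methoxybenzene | COc1ccc(Br)cc1OCc1ccccc1 | starting material
2 | 3-(bromomethyl)cyclobutan-1-one | O=C1CC(CBr)C1 | starting material
3 | 3-[3-(benzyloxy)-4-methoxybenzyl]cyclobutan-1-one | COc1ccc(CC2CC(=O)C2)cc1OCc1ccccc1 | intermediate
4 | 3-[3-(benzyloxy)-4-methoxybenzyl]-1-hydroperoxycyclobutan-1-ol (Criegee perhydrate) | COc1ccc(CC2CC(O)(OO)C2)cc1OCc1ccccc1 | intermediate
5 | (R)-4-[3-(benzyloxy)-4-methoxybenzyl]dihydrofuran-2(3H)-one | COc1ccc(C[C@H]2COC(=O)C2)cc1OCc1ccccc1 | intermediate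
6 | 3-(benzyloxy)-4-methoxybenzaldehyde | COc1ccc(C=O)cc1OCc1ccccc1 | starting material
7 | lithium enolate of 5 | COc1ccc(C[C@H]2COC([O-])=C2)cc1OCc1ccccc1.[Li+] | intermediate
8 | lithium alkoxide of (3S,4R)-4-[3-(benzyloxy)-4-methoxybenzyl]-3-{[3-(benzyloxy)-4-methoxyphenyl](hydroxy)methyl}dihydrofuran-2(3H)-one (3,4-trans; both carbinol epimers) | COc1ccc(C[C@H]2COC(=O)[C@@H]2C([O-])c2ccc(OC)c(OCc3ccccc3)c2)cc1OCc1ccccc1.[Li+] | intermediate
9 | [3-(benzyloxy)-4-methoxyphenyl]{(3S,4R)-4-[3-(benzyloxy)-4-methoxybenzyl]-2-oxotetrahydrofuran-3-yl}methyl methanesulfonate (3,4-trans; both epimers at the mesylate carbon) | COc1ccc(C[C@H]2COC(=O)[C@@H]2C(OS(C)(=O)=O)c2ccc(OC)c(OCc3ccccc3)c2)cc1OCc1ccccc1 | intermediate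
10 | (R,E)-4-[3-(benzyloxy)-4-methoxybenzyl]-3-[3-(benzyloxy)-4-methoxybenzylidene]dihydrofuran-2(3H)-one | COc1ccc(C[C@H]2COC(=O)/C2=C/c2ccc(OC)c(OCc3ccccc3)c2)cc1OCc1ccccc1 | intermediate
11 | (3S,4R)-4-[3-(benzyloxy)-4-methoxybenzyl]-3-{(S)-[3-(benzyloxy)-4-methoxyphenyl](4,4,5,5-tetramethyl-1,3,2-dioxaborolan-2-yl)methyl}dihydrofuran-2(3H)-one (3,4-cis) | COc1ccc(C[C@H]2COC(=O)[C@H]2[C@H](B2OC(C)(C)C(C)(C)O2)c2ccc(OC)c(OCc3ccccc3)c2)cc1OCc1ccccc1 | intermediate
12 | (3S,4R)-4-[3-(benzyloxy)-4-methoxybenzyl]-3-{(S)-[3-(benzyloxy)-4-methoxyphenyl](4,4,5,5-tetramethyl-1,3,2-dioxaborolan-2-yl)methyl}tetrahydrofuran-2-ol (C2 epimers) | COc1ccc(C[C@H]2COC(O)[C@H]2[C@H](B2OC(C)(C)C(C)(C)O2)c2ccc(OC)c(OCc3ccccc3)c2)cc1OCc1ccccc1 | intermediate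
13 | 2-{(S)-[3-(benzyloxy)-4-methoxyphenyl][(3S,4R)-4-[3-(benzyloxy)-4-methoxybenzyl]tetrahydrofuran-3-yl]methyl}-4,4,5,5-tetramethyl-1,3,2-dioxaborolane | COc1ccc(C[C@H]2COC[C@H]2[C@H](B2OC(C)(C)C(C)(C)O2)c2ccc(OC)c(OCc3ccccc3)c2)cc1OCc1ccccc1 | intermediate
14 | 2-methoxy-5-{[(3R,4S)-4-[(S)-(3-hydroxy-4-methoxyphenyl)(4,4,5,5-tetramethyl-1,3,2-dioxaborolan-2-yl)methyl]tetrahydrofuran-3-yl]methyl}phenol | COc1ccc(C[C@H]2COC[C@H]2[C@H](B2OC(C)(C)C(C)(C)O2)c2ccc(OC)c(O)c2)cc1O | intermediate
15 | borate ester of 16: 2-{(S)-(3-hydroxy-4-methoxyphenyl)[(3S,4R)-4-(3-hydroxy-4-methoxybenzyl)tetrahydrofuran-3-yl]methoxy}-4,4,5,5-tetramethyl-1,3,2-dioxaborolane | COc1ccc(C[C@H]2COC[C@H]2[C@H](OB2OC(C)(C)C(C)(C)O2)c2ccc(OC)c(O)c2)cc1O | intermediate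
16 | (S)-[(3S,4R)-4-(3-hydroxy-4-methoxybenzyl)tetrahydrofuran-3-yl](3-hydroxy-4-methoxyphenyl)methanol | COc1ccc(C[C@H]2COC[C@H]2[C@H](O)c2ccc(OC)c(O)c2)cc1O | target

Total step count: 8
Longest linear sequence: 8 steps (1/2 → 3 → 5 → 10 → 11 → 12 → 13 → 14 → 16)

Steps most likely to fail

1. Step 4. What may go wrong: poor facial selectivity in the protonation of the copper enolate (C3 epimer, 3,4-trans), a mismatch between ligand and substrate bias at the benzylic carbon, or base-induced removal of the γ-proton at C4 that erodes its configuration. Fallback (sets out from 10, comes back at 16): the carbonyl is removed first and the two centres are then set by a substrate-controlled syn hydroboration. Reduction of 10 with i-Bu2AlH (CH2Cl2, −78 °C) should give the allylic lactol (4R,E)-4-[3-(benzyloxy)-4-methoxybenzyl]-3-[3-(benzyloxy)-4-methoxybenzylidene]tetrahydrofuran-2-ol F1. Et3SiH/BF3·OEt2 (CH2Cl2, −78 °C) should reduce it to (R,E)-3-[3-(benzyloxy)-4-methoxybenzyl]-4-[3-(benzyloxy)-4-methoxybenzylidene]tetrahydrofuran F2. Hydroboration with BH3·THF (0 °C to rt) should place boron on the less substituted benzylic carbon and deliver H and B syn from the face anti to the benzyl group. Oxidation with NaBO3·4H2O should then give (S)-{(3S,4R)-4-[3-(benzyloxy)-4-methoxybenzyl]tetrahydrofuran-3-yl}[3-(benzyloxy)-4-methoxyphenyl]methanol F3. Brief hydrogenolysis (H2, Pd/C, EtOAc) of F3 should give 16.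

2. Step 6. What may go wrong: epimerisation at C3 through the ring-opened γ-hydroxy aldehyde tautomer of the lactol, or elimination to the cyclic enol ether, before hydride capture. Fallback (sets out from 11, comes back at 13): reductive acetylation in place of the free lactol. Lactone 11 is reduced with i-Bu2AlH (CH2Cl2, −78 °C) and the aluminium hemiacetal is trapped in the same flask with Ac2O/pyridine/DMAP. This should give (3S,4R)-4-[3-(benzyloxy)-4-methoxybenzyl]-3-{(S)-[3-(benzyloxy)-4-methoxyphenyl](4,4,5,5-tetramethyl-1,3,2-dioxaborolan-2-yl)methyl}tetrahydrofuran-2-yl acetate F4, which cannot ring-open. Et3SiH with trimethylsilyl triflate (CH2Cl2, −78 °C) should then reduce F4 to 13.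

3. Step 2. What may go wrong: insufficient discrimination between the enantiotopic methylene groups for a flexible arylmethyl substituent, so that the lactone forms with low enantiomeric purity. Fallback (sets out from 3, comes back at 5): auxiliary-controlled ring expansion. Ketone 3 is ketalised with anti-pentane-2,4-diol (enantiomer chosen for the R lactone; TsOH, benzene, Dean–Stark) to give 2-[3-(benzyloxy)-4-methoxybenzyl]-trans-6,8-dimethyl-5,9-dioxaspiro[3.5]nonane F5. Oxidation with mCPBA and SnCl4 (CH2Cl2, −78 °C) makes the two ring C–C bonds diastereotopic in the Lewis-acid-opened ketal, and aqueous work-up should release 5 and the diol.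

Further compounds
F1 | step 4 | (4R,E)-4-[3-(benzyloxy)-4-methoxybenzyl]-3-[3-(benzyloxy)-4-methoxybenzylidene]tetrahydrofuran-2-ol | COc1ccc(C[C@H]2COC(O)/C2=C/c2ccc(OC)c(OCc3ccccc3)c2)cc1OCc1ccccc1
F2 | step 4 | (R,E)-3-[3-(benzyloxy)-4-methoxybenzyl]-4-[3-(benzyloxy)-4-methoxybenzylidene]tetrahydrofuran | COc1ccc(C[C@H]2COC/C2=C/c2ccc(OC)c(OCc3ccccc3)c2)cc1OCc1ccccc1
F3 | step 4 | (S)-{(3S,4R)-4-[3-(benzyloxy)-4-methoxybenzyl]tetrahydrofuran-3-yl}[3-(benzyloxy)-4-methoxyphenyl]methanol | COc1ccc(C[C@H]2COC[C@H]2[C@H](O)c2ccc(OC)c(OCc3ccccc3)c2)cc1OCc1ccccc1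
F4 | step 6 | (3S,4R)-4-[3-(benzyloxy)-4-methoxybenzyl]-3-{(S)-[3-(benzyloxy)-4-methoxyphenyl](4,4,5,5-tetramethyl-1,3,2-dioxaborolan-2-yl)methyl}tetrahydrofuran-2-yl acetate | COc1ccc(C[C@H]2COC(OC(C)=O)[C@H]2[C@H](B2OC(C)(C)C(C)(C)O2)c2ccc(OC)c(OCc3ccccc3)c2)cc1OCc1ccccc1
F5 | step 2 | 2-[3-(benzyloxy)-4-methoxybenzyl]-trans-6,8-dimethyl-5,9-dioxaspiro[3.5]nonane (one enantiomer; diol unit drawn without its configuration) | CC1CC(C)OC2(CC(Cc3ccc(OC)c(OCc4ccccc4)c3)C2)O1
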